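## The problem

Compound 23 is the mono-ether that magnolol (19) forms through one phenolic oxygen with C4 of a cis-fused eudesmane-4,11-diol (eudesmane numbering is used for the terpene part throughout). Rings A and B are six-membered carbocycles sharing the C5–C10 bond; C10 is a methyl-bearing quaternary carbon, C5 carries a hydrogen, C7 a 2-hydroxyprop-2-yl group, and C4 a methyl group and the aryloxy group. The four stereocentres are C4 (R), C5 (S), C7 (R) and C10 (R): the C4 methyl, H-5, the C7 side chain and the C10 methyl all lie on the β face, and the aryloxy group is axial on the concave α face. C7 and C10 stand 1,4 across ring B and cannot be corrected once made, so they must be set together and in the absolute sense. C5 can be adjusted only while C4 is a carbonyl. C4 can be left to the end: with the bulky C7 group equatorial, the folded cis-decalin places the C9 methylene syn-axial over the α face of C4, so a carbon nucleophile must enter from β. The C4–O bond is a hindered tertiary alkyl aryl ether that cannot be made by displacement, and both it and the C11 tertiary alcohol ionize or eliminate in strong acid. The two allyl groups and the free phenol rule out hydrogenation, electrophilic halogen and alkene-isomerizing conditions once magnolol is in place. The feature that makes the plan possible is the position of the C4 carbonyl between a methylene and the epimerizable ring-fusion methine C5. In a 4-oxo cis-decalin the trans isomer competes, but in the five-membered analogue of ring A that lacks C3 (a hydrindan-1-one, as in 15-oxo steroids with a 14β hydrogen) the cis fusion is the stable one. Ring A can therefore be made as a cyclopentanone with secure cis fusion and then enlarged by inserting C3 on the methylene side.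

## Retrosynthesis

**23 to 22.** The O–Si bond at C11 is cut. The tertiary alcohol is carried as its triethylsilyl ether 22 because a free tertiary hydroxyl would bind the Lewis acids used earlier and would invite dehydration. The forward step must remove silicon without acid, since the C4 ether is acid-labile.

**22 to 21.** The C4–C15 bond is cut, leading back to spiroketal 21, in which C4 carries both magnolol oxygens. The neighbouring cuts are worse: O-arylation of a hindered tertiary alcohol is the hardest bond to make in the molecule, and capture of a C4 cation by the phenol gives no reliable stereocontrol and competes with ring alkylation. In 21 C4 is not a stereocentre, and the symmetry of magnolol makes the two C–O bonds equivalent. The forward reaction (Me3Al) must deliver methyl to the β face of the aryloxycarbenium ion, which the decalin shape provides.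

**21 to 18 and 19.** Both C4–O bonds are cut, giving decalone 18 and commercial magnolol 19. This removes all aromatic carbons and the allyl groups in one operation. The forward ketalization must be mild enough to keep C5 and the silyl ether intact.

**18 to 15 and 16 (key disconnection).** The C2–C3 and C3–C4 bonds are cut and C3 is excised, giving cis-hydrindanone 15 and trimethylsilyldiazomethane 16. Against a direct decalone synthesis, this moves the formation of the C5 stereocentre into a ring system where cis is the thermodynamic fusion. The forward step must insert the carbon on the methylene side (migration of C2, not C5) and leave C5 untouched.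

**15 to 14 to 13.** Saturation of C8=C9 leads to hydrindenone 14. Cutting C5–C10 and C6–C7 opens both rings to the acyclic (6Z,8E)-trienone 13 (intramolecular Diels–Alder). This one cut removes three stereocentres and two rings. The forward reaction needs a chiral Lewis acid for absolute control, the Z placement of the tether on the diene for cis fusion, and the E geometry at the other end for the cis relation of the C10 methyl and the C7 side chain.

**13 to 12 to 11 and 3.** The vinyl ketone is taken back to allylic alcohol 12 so that the sensitive enone appears only at the moment of use. The C8–C9 bond of the diene is then cut (Suzuki–Miyaura) into (Z)-alkenyl iodide 11 and (E)-alkenylboronate 3. Cutting between the two alkenes lets each geometry be made separately by a stereospecific addition to an alkyne.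

**11 to 10 to 9 to 4 and 5.** The C4–C5 bond is cut (vinyl Grignard addition to aldehyde 10). The aldehyde is unmasked from dioxolane 9 before any acid-sensitive group exists. The C1–C10 and C9–I bonds of 9 come from syn carbocupration of propyne (5) with the copper reagent 7, derived from the Grignard reagent 6 of bromo acetal 4, followed by iodinolysis of alkenylcopper 8.

**3 to 2 to 1.** The C8–B bond is cut (hydroboration of silyl ether 2), and the O–Si bond leads to commercial 2-methylbut-3-yn-2-ol (1), which supplies C7, C8, C11, C12 and C13.

## Roads not taken

**Alternative 1:** The cut goes through C4–C5 and C9–C10 and opens both rings to an acyclic magnolol ketal A2 with a Z trisubstituted olefin and a terminal silyl enol ether. In the forward key step SnCl4 would ionize the ketal to a C4 aryloxycarbenium ion, which adds to C5; the C10 cation is trapped by the enol ether carbon C9 to give the 8-oxo, 11-O-silyl derivative A1.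
- Merits: this is the most convergent idea. Magnolol is carried in as the initiating group, so the tertiary aryl ether, both rings and the C4, C5 and C10 centres arise in one step with no separate methyl delivery.
- Weak points: C7 must be made enantioselectively beforehand and sits next to the enol ether. Z olefins cyclize through less ordered, often stepwise paths, so both the cis fusion and the C4 configuration (which depends on the oxocarbenium geometry) are uncertain. The allyl groups and the electron-rich phenol ring compete for the cations. A1 carries a C8 ketone that must be removed in the presence of allyl groups and an acid-labile ether, which costs several steps.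
- Comparison: on paper Alternative 1 is shorter and better in convergence. The chosen plan sets against it that each stereocentre has its own understood control element (catalyst and diene geometry for C7 and C10, thermodynamics for C5, decalin shape for C4) and that no surplus oxygen has to be removed.

**Alternative 2:** The cut goes through C5–C10 and C6–C7 of the decalin itself. The homologous (7Z,9E)-decatrienone A4 would cyclize under the same oxazaborolidinium catalysis to cis-octalone A3, whose hydrogenation gives 18 directly.
- Merits: it is one step shorter, needs no diazo reagent and raises no question of migration regiochemistry.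
- Weak points: the four-atom tether makes the cyclization of an already sluggish Z diene slower, which leaves more time for ionization of the dienyl silyl ether and for uncatalysed background reaction. The cis fusion of A3 is kinetic only: the ketone sits next to C5 under a strong Lewis acid, and nothing corrects an erosion.
- Comparison: in step count and reagent safety Alternative 2 is as good or better and would be preferred if A3 proved configurationally robust. The chosen plan sets against it the faster five-ring-forming cycloaddition and a thermodynamic safety net for C5 up to ketone 15, at the price of one extra, well-precedented step.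

**Alternative 3:** The cut goes through C4–C5 and C1–C10 (ring A only). The silylated carvone hydrate A6, from (S)-carvone, would react with 2-silyloxy diene A7 under EtAlCl2 to give the cis-fused adduct A5.
- Merits: the absolute configuration comes from the chiral pool with no reliance on a catalyst model. Lewis-acid Diels–Alder reactions of 2-methylcyclohexenones are well known, and the quaternary C10 and the cis fusion are set directly, syn to the C7 group.
- Weak points: the oxygens end up at C3 and C9 and none at C4. C4 arrives as a CH(CH3) centre that must be destroyed to install the ether, which returns to the O-arylation of a tertiary alcohol. Two carbonyl groups must also be removed.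
- Comparison: Alternative 3 is better in the source and certainty of absolute configuration. The chosen plan sets against it the correct placement of the single carbonyl at C4, which is used twice (ring expansion, then ether formation), and far fewer functional-group corrections.

Key step: step 10

Remark (assumption): the facial sense of the cycloaddition catalyst in step 8 is assigned from the α-C–H···O binding model for vinyl ketones, which calls for the catalyst derived from (R)-α,α-diphenylprolinol; the enantiomeric catalyst is equally available.

## Route

Step 1
Reactants: 1 2-methylbut-3-yn-2-ol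
Product: 2 triethyl[(2-methylbut-3-yn-2-yl)oxy]silane
Conditions: Et3SiCl, imidazole, DMAP (cat.), DMF, 0 °C to rt
Reagents that add atoms: chlorotriethylsilane, CC[Si](Cl)(CC)CC
Why: Silyl ether formation at a tertiary propargylic alcohol that is unhindered on the alkyne side; a tertiary triethylsilyl ether is a poor Lewis base, should survive the Lewis acids of steps 8, 10 and 12, and leaves with fluoride without acid.

Step 2
Reactants: 2 triethyl[(2-methylbut-3-yn-2-yl)oxy]silane
Product: 3 triethyl{[(3E)-2-methyl-4-(4,4,5,5-tetramethyl-1,3,2-dioxaborolan-2-yl)but-3-en-2-yl]oxy}silane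
Conditions: pinacolborane, Cp2Zr(H)Cl (5 mol %), Et3N (10 mol %), neat, 60 °C
Reagents that add atoms: pinacolborane, CC1(C)OBOC1(C)C
Why: Zirconium-catalysed hydroboration of a terminal alkyne: syn addition with boron at the terminal carbon gives the (E)-alkenylboronate, and the bulky silyloxy group reinforces this regiochemistry.

Step 3
Reactants: 4 2-(2-bromoethyl)-1,3-dioxolane; 5 propyne
Product: 9 2-[(3Z)-4-iodo-3-methylbut-3-en-1-yl]-1,3-dioxolane, via Grignard reagent 6 (not isolated), via alkylcopper 7 (not isolated), via alkenylcopper 8 (not isolated)
Conditions: Mg, THF, 25 °C; CuBr·SMe2, Et2O–Me2S, −45 °C; propyne, −25 °C; I2, THF, −78 to 0 °C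
Reagents that add atoms: iodine, I-I
Why: Grignard formation, transmetallation to the alkylcopper and syn carbocupration of a terminal alkyne put the alkyl group on the internal carbon and copper on the terminal carbon on the same side; iodinolysis goes with retention, so iodine and the acetal chain are cis (Z), the geometry that later places the tether on the inside of the diene.

Step 4
Reactants: 9 2-[(3Z)-4-iodo-3-methylbut-3-en-1-yl]-1,3-dioxolane
Product: 10 (4Z)-5-iodo-4-methylpent-4-enal
Conditions: 2 M aq HCl, THF, rt
Reagents that add atoms: water, O
Why: Acid-catalysed acetal hydrolysis, placed here because the alkenyl iodide tolerates aqueous acid whereas the dienyl tertiary silyl ether made later would not.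

Step 5
Reactants: 10 (4Z)-5-iodo-4-methylpent-4-enal
Product: 11 (6Z)-7-iodo-6-methylhepta-1,6-dien-3-ol (racemic at C3)
Conditions: CH2=CHMgBr, THF, −78 °C
Reagents that add atoms: vinylmagnesium bromide, C=C[Mg]Br
Why: Grignard 1,2-addition to an aldehyde supplies C5 and C6; the carbinol centre is racemic and is erased by the oxidation of step 7.

Step 6
Reactants: 11 (6Z)-7-iodo-6-methylhepta-1,6-dien-3-ol; 3 triethyl{[(3E)-2-methyl-4-(4,4,5,5-tetramethyl-1,3,2-dioxaborolan-2-yl)but-3-en-2-yl]oxy}silane
Product: 12 (6Z,8E)-6,10-dimethyl-10-(triethylsilyloxy)undeca-1,6,8-trien-3-ol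
Conditions: Pd(dppf)Cl2 (5 mol %), Cs2CO3, THF–H2O, 40 °C
Reagents that add atoms: none
Why: Suzuki–Miyaura coupling of an alkenyl iodide with an alkenylboronate forms C8–C9 with retention of both geometries; the free secondary alcohol and the silyl ether tolerate the mild aqueous base.

Step 7
Reactants: 12 (6Z,8E)-6,10-dimethyl-10-(triethylsilyloxy)undeca-1,6,8-trien-3-ol
Product: 13 (6Z,8E)-6,10-dimethyl-10-(triethylsilyloxy)undeca-1,6,8-trien-3-one
Conditions: Dess–Martin periodinane, NaHCO3, CH2Cl2, 0 °C
Reagents that add atoms: none
Why: Dess–Martin oxidation of an allylic alcohol under bicarbonate buffer gives the vinyl ketone without touching the diene or the silyl ether; the trienone is used at once to forestall uncatalysed cyclization and polymerization.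

Step 8
Reactants: 13 (6Z,8E)-6,10-dimethyl-10-(triethylsilyloxy)undeca-1,6,8-trien-3-one
Product: 14 (3aR,6S,7aS)-3a-methyl-6-[2-(triethylsilyloxy)propan-2-yl]-2,3,3a,6,7,7a-hexahydro-1H-inden-1-one
Conditions: oxazaborolidinium triflimide from (R)-α,α-diphenylprolinol, o-tolylboroxine and Tf2NH (20 mol %), CH2Cl2, −78 to −40 °C
Reagents that add atoms: none
Why: Lewis-acid-catalysed intramolecular Diels–Alder reaction of a 1,6,8-nonatrien-3-one: the cationic oxazaborolidine binds the vinyl ketone and shields one face, so that C5–C10 and C6–C7 should form on the re face of C5. Because the tether sits on the Z side of the diene, only the cis-fused mode with the carbonyl exo is within reach, and suprafacial addition to the (Z,E)-diene places the C10 methyl and the C7 side chain (both outside groups) cis, so C5, C7 and C10 are set in one event.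

Step 9
Reactants: 14 (3aR,6S,7aS)-3a-methyl-6-[2-(triethylsilyloxy)propan-2-yl]-2,3,3a,6,7,7a-hexahydro-1H-inden-1-one
Product: 15 (3aS,6R,7aS)-3a-methyl-6-[2-(triethylsilyloxy)propan-2-yl]octahydro-1H-inden-1-one
Conditions: H2 (1 atm), Pt/C (5 %), EtOAc, rt
Reagents that add atoms: none
Why: Heterogeneous hydrogenation of the cis-disubstituted C8=C9 bond creates no stereocentre; platinum is preferred to palladium to limit double-bond migration toward C7, and ethyl acetate spares the silyl ether. The cis fusion is the stable one for this hydrindan-1-one, so any epimerization at C5 up to this point corrects itself.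

Step 10
Reactants: 15 (3aS,6R,7aS)-3a-methyl-6-[2-(triethylsilyloxy)propan-2-yl]octahydro-1H-inden-1-one; 16 trimethylsilyldiazomethane
Product: 18 (4aR,7R,8aS)-4a-methyl-7-[2-(triethylsilyloxy)propan-2-yl]octahydronaphthalen-1(2H)-one, via α-silyl ketone 17 (not isolated)
Conditions: Me3SiCHN2 (hexanes), BF3·OEt2, CH2Cl2, −78 to −40 °C; aq NaHCO3, then silica gel (protodesilylation)
Reagents that add atoms: none
Why: BF3 activates the C4 carbonyl of 15, the diazo carbon of 16 adds to it, and the β-oxido diazonium ion loses N2 with a 1,2-shift of a ring carbon from C4 to the new carbon C3; the closest known reaction type is exactly this Lewis-acid-promoted silyldiazomethane homologation of cyclopentanones and cyclohexanones. Ring A is not closed by a cyclization: it is enlarged from five to six members by migration of C2, which makes the C2–C3 bond after the addition has made C3–C4, so no ring-closure mode in the usual sense applies. No new stereocentre survives, because C3 becomes a methylene once the silyl group of 17 is lost on work-up, and C5, C7 and C10 are spectators of a migration on the other side of the carbonyl. The selectivity needed is migration of the methylene C2 in preference to the ring-fusion methine C5: the bulky Me3Si group on the diazo carbon turns away from the branched, neopentyl-type C5 flank, which places the C4–C2 bond antiperiplanar to the departing N2, in line with the known preference of this reagent for the less substituted α-carbon. A second insertion is held back because the α-silyl group of 17 shields the new carbonyl until the diazo reagent is consumed. Low temperature and the absence of base carry the cis fusion secured in 15 into the decalone.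

Step 11
Reactants: 18 (4aR,7R,8aS)-4a-methyl-7-[2-(triethylsilyloxy)propan-2-yl]octahydronaphthalen-1(2H)-one; 19 magnolol (5,5'-diallylbiphenyl-2,2'-diol)
Product: 21 (4a'R,7'R,8a'S)-2,10-diallyl-4a'-methyl-7'-[2-(triethylsilyloxy)propan-2-yl]octahydro-2'H-spiro[dibenzo[d,f][1,3]dioxepine-6,1'-naphthalene], via dimethyl ketal 20 (not isolated)
Conditions: HC(OMe)3, MeOH, PPTS (cat.), rt; evaporate; then 19, PPTS (cat.), toluene, 5 Å molecular sieves, 50 °C
Reagents that add atoms: none
Why: Acid-catalysed ketalization by way of the dimethyl ketal: the orthoformate converts the hindered ketone to 20 irreversibly, and exchange with the biphenol, driven by removal of methanol, closes the dibenzo-1,3-dioxepine as known for 2,2'-biphenols. The weak buffered acid is meant to spare the tertiary silyl ether and to avoid enol ether formation toward C5; C4 is not a stereocentre in 21 because its two oxygens are constitutionally equivalent.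

Step 12
Reactants: 21 (4a'R,7'R,8a'S)-2,10-diallyl-4a'-methyl-7'-[2-(triethylsilyloxy)propan-2-yl]octahydro-2'H-spiro[dibenzo[d,f][1,3]dioxepine-6,1'-naphthalene]
Product: 22 5,5'-diallyl-2'-({(1R,4aR,7R,8aS)-1,4a-dimethyl-7-[2-(triethylsilyloxy)propan-2-yl]decahydronaphthalen-1-yl}oxy)biphenyl-2-ol
Conditions: Me3Al (4 equiv), CH2Cl2, −78 to 0 °C; aq potassium sodium tartrate
Reagents that add atoms: trimethylaluminium, C[Al](C)C
Why: Alkylative cleavage of a ketal by a trialkylaluminium: aluminium binds one aryloxy oxygen, the C4–O bond ionizes to an aryloxycarbenium ion paired with the aluminium phenoxide, and methyl is transferred to C4; both oxygens are equivalent, so either cleavage gives the same ether. With the C7 group equatorial the cis-decalin holds the C9 methylene syn-axial over the α face of C4, so methyl should enter equatorially from the β face and give the 4β-methyl, 4α-aryloxy (4R) configuration.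

Step 13
Reactants: 22 5,5'-diallyl-2'-({(1R,4aR,7R,8aS)-1,4a-dimethyl-7-[2-(triethylsilyloxy)propan-2-yl]decahydronaphthalen-1-yl}oxy)biphenyl-2-ol
Product: 23 5,5'-diallyl-2'-{[(1R,4aR,7R,8aS)-7-(2-hydroxypropan-2-yl)-1,4a-dimethyldecahydronaphthalen-1-yl]oxy}biphenyl-2-ol (target)
Conditions: Bu4NF, THF, rt to 45 °C
Reagents that add atoms: none
Why: Fluoride cleavage of the tertiary triethylsilyl ether under non-acidic conditions leaves the acid-labile tertiary aryl ether, the phenol and the allyl groups untouched.

## Compound list

1 | 2-methylbut-3-yn-2-ol | CC(C)(O)C#C | starting material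
2 | triethyl[(2-methylbut-3-yn-2-yl)oxy]silane | CC(C)(O[Si](CC)(CC)CC)C#C | intermediate
3 | triethyl{[(3E)-2-methyl-4-(4,4,5,5-tetramethyl-1,3,2-dioxaborolan-2-yl)but-3-en-2-yl]oxy}silane | CC(C)(O[Si](CC)(CC)CC)/C=C/B1OC(C)(C)C(C)(C)O1 | intermediate
4 | 2-(2-bromoethyl)-1,3-dioxolane | BrCCC1OCCO1 | starting material
5 | propyne | CC#C | starting material
6 | [2-(1,3-dioxolan-2-yl)ethyl]magnesium bromide | Br[Mg]CCC1OCCO1 | intermediate (not isolated)
7 | [2-(1,3-dioxolan-2-yl)ethyl]copper (MgBr2/SMe2 complex) | [Cu]CCC1OCCO1 | intermediate (not isolated)
8 | [(1Z)-4-(1,3-dioxolan-2-yl)-2-methylbut-1-en-1-yl]copper | [Cu]/C=C(C)\CCC1OCCO1 | intermediate (not isolated)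
9 | 2-[(3Z)-4-iodo-3-methylbut-3-en-1-yl]-1,3-dioxolane | I/C=C(C)\CCC1OCCO1 | intermediate
10 | (4Z)-5-iodo-4-methylpent-4-enal | I/C=C(C)\CCC=O | intermediate
11 | (6Z)-7-iodo-6-methylhepta-1,6-dien-3-ol (racemic) | I/C=C(C)\CCC(O)C=C | intermediate
12 | (6Z,8E)-6,10-dimethyl-10-(triethylsilyloxy)undeca-1,6,8-trien-3-ol (racemic carbinol) | CC(C)(O[Si](CC)(CC)CC)/C=C/C=C(C)\CCC(O)C=C | intermediate
13 | (6Z,8E)-6,10-dimethyl-10-(triethylsilyloxy)undeca-1,6,8-trien-3-one | CC(C)(O[Si](CC)(CC)CC)/C=C/C=C(C)\CCC(=O)C=C | intermediate
14 | (3aR,6S,7aS)-3a-methyl-6-[2-(triethylsilyloxy)propan-2-yl]-2,3,3a,6,7,7a-hexahydro-1H-inden-1-one (cis-fused; 3a-methyl, H-7a and side chain on one face) | O=C1CC[C@]2(C)C=C[C@@H](C(C)(C)O[Si](CC)(CC)CC)C[C@@H]21 | intermediate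
15 | (3aS,6R,7aS)-3a-methyl-6-[2-(triethylsilyloxy)propan-2-yl]octahydro-1H-inden-1-one (cis-fused) | O=C1CC[C@]2(C)CC[C@@H](C(C)(C)O[Si](CC)(CC)CC)C[C@@H]21 | intermediate
16 | trimethylsilyldiazomethane | C[Si](C)(C)C=[N+]=[N-] | starting material
17 | 2-(trimethylsilyl) derivative of 18 (silicon on C3 in eudesmane numbering; both C3 epimers) | O=C1C([Si](C)(C)C)CC[C@]2(C)CC[C@@H](C(C)(C)O[Si](CC)(CC)CC)C[C@@H]21 | intermediate (not isolated)
18 | (4aR,7R,8aS)-4a-methyl-7-[2-(triethylsilyloxy)propan-2-yl]octahydronaphthalen-1(2H)-one (cis-fused 4-ketone) | O=C1CCC[C@]2(C)CC[C@@H](C(C)(C)O[Si](CC)(CC)CC)C[C@@H]21 | intermediate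
19 | magnolol (5,5'-diallylbiphenyl-2,2'-diol) | C=CCc1ccc(O)c(-c2cc(CC=C)ccc2O)c1 | starting material
20 | (4aR,7R,8aS)-1,1-dimethoxy-4a-methyl-7-[2-(triethylsilyloxy)propan-2-yl]decahydronaphthalene | COC1(OC)CCC[C@]2(C)CC[C@@H](C(C)(C)O[Si](CC)(CC)CC)C[C@@H]21 | intermediate (not isolated)
21 | (4a'R,7'R,8a'S)-2,10-diallyl-4a'-methyl-7'-[2-(triethylsilyloxy)propan-2-yl]octahydro-2'H-spiro[dibenzo[d,f][1,3]dioxepine-6,1'-naphthalene] (magnolol ketal of 18) | C=CCc1ccc2c(c1)-c1cc(CC=C)ccc1OC1(O2)CCC[C@]3(C)CC[C@@H](C(C)(C)O[Si](CC)(CC)CC)C[C@@H]31 | intermediate
22 | 5,5'-diallyl-2'-({(1R,4aR,7R,8aS)-1,4a-dimethyl-7-[2-(triethylsilyloxy)propan-2-yl]decahydronaphthalen-1-yl}oxy)biphenyl-2-ol | C=CCc1ccc(O)c(-c2cc(CC=C)ccc2O[C@]2(C)CCC[C@]3(C)CC[C@@H](C(C)(C)O[Si](CC)(CC)CC)C[C@@H]32)c1 | intermediate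
23 | 5,5'-diallyl-2'-{[(1R,4aR,7R,8aS)-7-(2-hydroxypropan-2-yl)-1,4a-dimethyldecahydronaphthalen-1-yl]oxy}biphenyl-2-ol | C=CCc1ccc(O)c(-c2cc(CC=C)ccc2O[C@]2(C)CCC[C@]3(C)CC[C@@H](C(C)(C)O)C[C@@H]32)c1 | target

## Step count and least certain steps

Total: 13 steps. Longest linear sequence: 11 steps (4 to 23 through steps 3–13); the boronate branch (1 to 3) has 2 steps.

**Step 10 (key step).** Three things may go wrong. The ring-fusion carbon C5 may migrate in competition with C2, since more substituted carbons are the better migrating groups in the absence of the steric bias of the silyl reagent. A second insertion may give a seven-membered ketone. The BF3-complexed ketone may enolize and erode C5, or the silyl ether may be lost. The fallback fixes the regiochemistry by enolate formation instead of migratory aptitude. It sets out from 15: kinetic deprotonation on the methylene side (LiN(i-Pr)2, Me3SiCl, THF, −78 °C) gives the trimethylsilyl enol ether F1; Simmons–Smith cyclopropanation (Et2Zn, CH2I2) gives the siloxycyclopropane F2; oxidative ring opening with FeCl3 in DMF cleaves the internal cyclopropane bond to the ring-enlarged β-chloro ketone F3; NaOAc in methanol eliminates HCl to the enone F4; hydrogenation (H2, Pt/C, EtOAc) returns to the route at 18.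

**Step 8.** The strongly acidic catalyst may ionize the dienyl tertiary silyl ether. The Z diene with a fully substituted terminus may react so slowly that the uncatalysed pathway lowers the enantiomeric purity. The face selection may not follow the binding model in this exo-only transition state. The fallback gives up catalytic control: 13 is cyclized thermally without acid (toluene, 90 °C, trace of 2,6-di-tert-butyl-4-methylphenol), which should give racemic cis-fused material, that is 14 together with its enantiomer F5. The enantiomers are separated by preparative chromatography on a chiral stationary phase (cellulose tris(3,5-dimethylphenylcarbamate)), and the route is rejoined at 14.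

**Step 11.** The hindered C4 ketone may not close the seven-membered diaryl ketal at equilibrium. Acid-catalysed enol ether formation toward C5 may epimerize the ring fusion. The tertiary silyl ether may be cleaved. The fallback replaces equilibrium ketalization by stepwise C–O bond formation. It sets out from 18: kinetic enolization on the C3 side and triflation (KN(SiMe3)2, PhNTf2, THF, −78 °C) give the enol triflate F6; palladium-catalysed C–O coupling with 19 (Pd2(dba)3, 2-(di-tert-butylphosphino)biphenyl, NaOt-Bu, toluene) gives the aryl enol ether F7, which still carries the second phenol; PPTS in CH2Cl2 at 0 °C protonates C3, and the pendant phenol adds to the aryloxycarbenium ion, returning to the route at 21.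

**Step 12.** The aryloxycarbenium ion may lose a proton to give an aryl enol ether in place of methyl transfer. The product, a tertiary ether next to an aluminium phenoxide, may ionize a second time. Methyl delivery may not be fully β-selective. The fallback makes the C4–C15 bond first and the C4–O–aryl bond second. It sets out from 18: MeMgBr with CeCl3 (THF, −78 °C) should add from the open β face to give the tertiary alcohol F8 (4α-hydroxy, 4β-methyl); its sodium alkoxide (NaN(SiMe3)2, toluene) is arylated with the diaryliodonium salt F9, which transfers the 4-allyl-2-bromophenyl group and gives the aryl ether F10; Suzuki–Miyaura coupling of F10 with the boronate F11 (Pd(OAc)2, 2-dicyclohexylphosphino-2',6'-dimethoxybiphenyl, K3PO4, toluene–H2O) builds the biaryl and returns to the route at 22.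

## Further compounds

F1 | step 10 | trimethylsilyl enol ether of 15 toward the ring methylene (3a-methyl-3-silyloxy-hexahydroindene, cis-fused) | C[Si](C)(C)OC1=CC[C@]2(C)CC[C@@H](C(C)(C)O[Si](CC)(CC)CC)C[C@@H]21
F2 | step 10 | siloxycyclopropane from F1 (methylene bridging C4 and C2; cyclopropane centres not assigned) | C[Si](C)(C)OC12CC1C[C@]1(C)CC[C@@H](C(C)(C)O[Si](CC)(CC)CC)C[C@@H]12
F3 | step 10 | 3-chloro derivative of 18 (chlorine β to the carbonyl, at C2 in eudesmane numbering; epimers) | O=C1CC(Cl)C[C@]2(C)CC[C@@H](C(C)(C)O[Si](CC)(CC)CC)C[C@@H]21
F4 | step 10 | (4aS,7R,8aS)-4a-methyl-7-[2-(triethylsilyloxy)propan-2-yl]-4a,5,6,7,8,8a-hexahydronaphthalen-1(4H)-one (2,3-enone of 18) | O=C1C=CC[C@]2(C)CC[C@@H](C(C)(C)O[Si](CC)(CC)CC)C[C@@H]21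
F5 | step 8 | (3aS,6R,7aR)-enantiomer of 14 | O=C1CC[C@@]2(C)C=C[C@H](C(C)(C)O[Si](CC)(CC)CC)C[C@H]21
F6 | step 11 | enol triflate of 18 (C3=C4 double bond, cis-fused) | FC(F)(F)S(=O)(=O)OC1=CCC[C@]2(C)CC[C@@H](C(C)(C)O[Si](CC)(CC)CC)C[C@@H]21
F7 | step 11 | mono enol ether of magnolol with 18 (aryloxy group on C4 of the C3=C4 alkene) | C=CCc1ccc(O)c(-c2cc(CC=C)ccc2OC2=CCC[C@]3(C)CC[C@@H](C(C)(C)O[Si](CC)(CC)CC)C[C@@H]32)c1
F8 | step 12 | (1R,4aR,7R,8aS)-1,4a-dimethyl-7-[2-(triethylsilyloxy)propan-2-yl]decahydronaphthalen-1-ol | O[C@]1(C)CCC[C@]2(C)CC[C@@H](C(C)(C)O[Si](CC)(CC)CC)C[C@@H]21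
F9 | step 12 | (4-allyl-2-bromophenyl)(2,4,6-trimethoxyphenyl)iodonium trifluoromethanesulfonate | C=CCc1ccc([I+]c2c(OC)cc(OC)cc2OC)c(Br)c1.[O-]S(=O)(=O)C(F)(F)F
F10 | step 12 | 4-allyl-2-bromophenyl ether of F8 | C=CCc1ccc(O[C@]2(C)CCC[C@]3(C)CC[C@@H](C(C)(C)O[Si](CC)(CC)CC)C[C@@H]32)c(Br)c1
F11 | step 12 | 4-allyl-2-(4,4,5,5-tetramethyl-1,3,2-dioxaborolan-2-yl)phenol | C=CCc1ccc(O)c(B2OC(C)(C)C(C)(C)O2)c1
A1 | alternative 1 | 8-oxo, 11-O-tert-butyldimethylsilyl derivative of the target | C=CCc1ccc(O)c(-c2cc(CC=C)ccc2O[C@]2(C)CCC[C@]3(C)CC(=O)[C@@H](C(C)(C)O[Si](C)(C)C(C)(C)C)C[C@@H]32)c1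
A2 | alternative 1 | magnolol ketal of the acyclic (Z)-olefinic methyl ketone with terminal trimethylsilyl enol ether | C=CCc1ccc2OC(C)(CCC/C(C)=C\C[C@H](C(C)(C)O[Si](C)(C)C(C)(C)C)C(=C)O[Si](C)(C)C)Oc3ccc(CC=C)cc3-c2c1
A3 | alternative 2 | cis-fused octal-8-en-4-one, 11-O-triethylsilyl | O=C1CCC[C@]2(C)C=C[C@@H](C(C)(C)O[Si](CC)(CC)CC)C[C@@H]21
A4 | alternative 2 | (7Z,9E)-7,11-dimethyl-11-(triethylsilyloxy)dodeca-1,7,9-trien-3-one | CC(C)(O[Si](CC)(CC)CC)/C=C/C=C(C)\CCCC(=O)C=C
A5 | alternative 3 | cis-fused adduct with C3 silyl enol ether, C4 methyl and C9 ketone | C[C@@H]1C(O[Si](C)(C)C)=CC[C@]2(C)C(=O)C[C@@H](C(C)(C)O[Si](CC)(CC)CC)C[C@H]12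
A6 | alternative 3 | (5S)-2-methyl-5-[2-(triethylsilyloxy)propan-2-yl]cyclohex-2-en-1-one (silylated hydrate of (S)-carvone) | CC1=CC[C@H](C(C)(C)O[Si](CC)(CC)CC)CC1=O
A7 | alternative 3 | (3Z)-3-(trimethylsilyloxy)penta-1,3-diene | C=C/C(O[Si](C)(C)C)=C/C
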